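**Strategy.** Everything rests on cutting the side chain inside its first prenyl unit, between the methyl-bearing olefinic carbon C3' and the methylene C4'. The feature exploited is the 1,5 relationship between the oxygen on ring carbon C1 of the quinone and C3': bonding that oxygen to C3' gives a chroman-2-one whose lactone carbon is C3'. Its ketene acetal phosphate, a 4H-chromene, is joined to the C26 homoallylic zinc reagent by Negishi coupling. Because the pyran ring holds the ring oxygen and C1' cis, a nickel-catalysed exchange of that oxygen for methyl then opens the ring, sets the 2'E olefin and frees the phenol that is oxidised to the quinone.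

Key step: step 10

Remark: quinone ring atoms are numbered C1 (C=O beside the prenylated carbon), C2 (OCH3), C3 (OH), C4 (C=O), C5 (CH3), C6 (side chain), and side-chain carbons C1' to C24'; compounds 1, 4, 8 (as the all-E isomer) and 10 are assumed to be purchasable.

**Step 1**
Reactants: 1 methyl 3,5-dihydroxy-4-methoxybenzoate
Product: 2 5-(hydroxymethyl)-2-methoxybenzene-1,3-diol
Conditions: LiAlH4, THF, 0 °C to reflux; then aq. HCl
Reagents that add atoms: none
Why: Hydride reduction of the aryl ester should stop at the benzylic alcohol, the two phenols being carried through as aluminium phenoxides.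

**Step 2**
Reactants: 2 5-(hydroxymethyl)-2-methoxybenzene-1,3-diol
Product: 3 2-methoxy-5-methylbenzene-1,3-diol
Conditions: H2 (1 atm), Pd/C, MeOH, cat. HCl, rt
Reagents that add atoms: none
Why: Hydrogenolysis of a benzylic C–O bond is fast for a para-methoxybenzylic alcohol under acid catalysis and should leave the ring intact.

**Step 3**
Reactants: 3 2-methoxy-5-methylbenzene-1,3-diol; 4 acrylic acid
Product: 5 7-hydroxy-8-methoxy-5-methylchroman-2-one
Conditions: Amberlyst-15, toluene, reflux, Dean–Stark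
Reagents that add atoms: none
Why: Acid-catalysed Friedel–Crafts conjugate alkylation and lactonisation can only use the two equivalent ring positions between OH and CH3, so the symmetry of 3 should fix the regiochemistry and leave the second hydroxyl as the future C3–OH.

**Step 4**
Reactants: 5 7-hydroxy-8-methoxy-5-methylchroman-2-one
Product: 6 8-methoxy-5-methyl-7-[(triisopropylsilyl)oxy]chroman-2-one
Conditions: iPr3SiCl, imidazole, DMF, rt
Reagents that add atoms: chlorotriisopropylsilane, CC(C)[Si](Cl)(C(C)C)C(C)C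
Why: Silylation of the only free phenol should give an ether that withstands amide base, organozinc and Grignard reagents.

**Step 5**
Reactants: 6 8-methoxy-5-methyl-7-[(triisopropylsilyl)oxy]chroman-2-one
Product: 7 8-methoxy-5-methyl-7-[(triisopropylsilyl)oxy]-4H-chromen-2-yl diphenyl phosphate
Conditions: KN(SiMe3)2 added to 6 and (PhO)2P(O)Cl, THF/HMPA, −78 °C
Reagents that add atoms: diphenyl chlorophosphate, O=P(Cl)(Oc1ccccc1)Oc1ccccc1
Why: O-Phosphorylation of the potassium lactone enolate (enol phosphate formation) should give the ketene acetal phosphate, the electrophile being present from the start so that the aryl ester enolate is trapped before it can open to a ketene.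

**Step 6**
Reactants: 8 (2E,6E,10E)-geranylgeraniol
Product: 9 (2E,6E,10E)-geranylgeranyl bromide
Conditions: PBr3, cat. pyridine, Et2O, 0 °C
Reagents that add atoms: phosphorus tribromide, BrP(Br)Br
Why: Bromination of the primary allylic alcohol at 0 °C should proceed by SN2 displacement without allylic transposition or loss of olefin geometry.

**Step 7**
Reactants: 9 (2E,6E,10E)-geranylgeranyl bromide; 10 1-(trimethylsilyl)propyne
Product: 12 (5E,9E,13E)-6,10,14,18-tetramethylnonadeca-5,9,13,17-tetraen-1-yne, via silylated enyne 11 (not isolated)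
Conditions: 10, n-BuLi, THF, −78 to −20 °C; 9, −78 °C to rt; then K2CO3, MeOH, rt
Reagents that add atoms: none
Why: Propargylic lithiation of 10 and SN2 alkylation by the allylic bromide should give the 1,5-enyne, and methanolysis then removes the C-silyl group.

**Step 8**
Reactants: 12 (5E,9E,13E)-6,10,14,18-tetramethylnonadeca-5,9,13,17-tetraen-1-yne
Product: 14 (3E,7E,11E,15E)-4,8,12,16,20-pentamethylhenicosa-3,7,11,15,19-pentaen-1-ol, via alkenylalane 13 (not isolated)
Conditions: AlMe3, Cp2ZrCl2 (cat.), CH2Cl2, 0 °C to rt; n-BuLi, THF, −78 °C; oxirane, −78 to 0 °C; then dilute aq. HCl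
Reagents that add atoms: trimethylaluminium, C[Al](C)C; oxirane, C1CO1
Why: Zirconium-catalysed carboalumination adds CH3 and Al syn across the terminal alkyne with Al on the terminal carbon, which sets the new E-trisubstituted olefin, and the alanate formed with n-BuLi should open oxirane with retention.

**Step 9**
Reactants: 14 (3E,7E,11E,15E)-4,8,12,16,20-pentamethylhenicosa-3,7,11,15,19-pentaen-1-ol
Product: 15 (3E,7E,11E,15E)-1-iodo-4,8,12,16,20-pentamethylhenicosa-3,7,11,15,19-pentaene
Conditions: I2, PPh3, imidazole, CH2Cl2, 0 °C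
Reagents that add atoms: iodine, II
Why: Appel-type iodination of the primary homoallylic alcohol should be clean at 0 °C and leave the trisubstituted olefins untouched.

**Step 10**
Reactants: 15 (3E,7E,11E,15E)-1-iodo-4,8,12,16,20-pentamethylhenicosa-3,7,11,15,19-pentaene; 7 8-methoxy-5-methyl-7-[(triisopropylsilyl)oxy]-4H-chromen-2-yl diphenyl phosphate
Product: 18 triisopropyl({8-methoxy-5-methyl-2-[(3E,7E,11E,15E)-4,8,12,16,20-pentamethylhenicosa-3,7,11,15,19-pentaen-1-yl]-4H-chromen-7-yl}oxy)silane, via alkyllithium 16 (not isolated), via alkylzinc chloride 17 (not isolated)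
Conditions: 15, t-BuLi (2.1 equiv), Et2O, −78 °C; ZnCl2, THF, −78 to 0 °C; then 7, Pd(PPh3)4 (5 mol %), THF, rt to 50 °C; aq. NH4Cl
Reagents that add atoms: none
Why: Lithium–iodine exchange and transmetalation give a homoallylic zinc reagent, and zerovalent palladium should insert into the C–O bond of the ketene acetal phosphate, take the alkyl group from zinc and form the C(sp2)–C(sp3) bond by reductive elimination, joining the lactone carbon (the later C3') to C4' of the chain. The closest known reaction type is the Negishi coupling of lactone-derived ketene acetal phosphates with alkylzinc halides, together with the homoallylzinc–alkenyl couplings used for 1,5-diene terpenoids. No ring is closed and no stereocentre is formed; the pyran ring is kept on purpose, because in it the ring oxygen and C1' (C4 of the chromene) are necessarily cis on the new trisubstituted enol ether double bond. The step needs selectivity for the enol phosphate C–O bond over the aryl C–O and Si–O bonds, which the activated vinyl phosphate and the PPh3 ligands should secure, and reductive elimination must outrun β-hydride loss, as is usual for primary homoallylic zinc partners. The four E olefins of the chain are remote from the metal and should not be affected.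

**Step 11**
Reactants: 18 triisopropyl({8-methoxy-5-methyl-2-[(3E,7E,11E,15E)-4,8,12,16,20-pentamethylhenicosa-3,7,11,15,19-pentaen-1-yl]-4H-chromen-7-yl}oxy)silane
Product: 19 2-[(2E,6E,10E,14E,18E)-3,7,11,15,19,23-hexamethyltetracosa-2,6,10,14,18,22-hexaen-1-yl]-6-methoxy-3-methyl-5-[(triisopropylsilyl)oxy]phenol
Conditions: MeMgBr (3 equiv), NiCl2(PPh3)2 (10 mol %), benzene, 70 °C; then aq. NH4Cl
Reagents that add atoms: methylmagnesium bromide, C[Mg]Br
Why: In this nickel-catalysed Kumada-type coupling of an enol ether C–O bond, zerovalent nickel should insert into the vinyl C–O bond with aryloxide as leaving group and replace oxygen by CH3 with retention, so CH3 ends cis to C1', the 2'E olefin is set and the ring opens to the phenol.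

**Step 12**
Reactants: 19 2-[(2E,6E,10E,14E,18E)-3,7,11,15,19,23-hexamethyltetracosa-2,6,10,14,18,22-hexaen-1-yl]-6-methoxy-3-methyl-5-[(triisopropylsilyl)oxy]phenol
Product: 21 3-demethylubiquinone-6, via silyloxyquinone 20 (not isolated)
Conditions: K2[ON(SO3)2] (2.2 equiv), KH2PO4, Bu4NHSO4 (cat.), CH2Cl2/H2O, 0 °C to rt; then Bu4NF, AcOH, THF, 0 °C
Reagents that add atoms: potassium nitrosodisulfonate, [K+].[K+].[O]N(S(=O)(=O)[O-])S(=O)(=O)[O-]
Why: In this Teuber oxidation the nitrosodisulfonate radical should convert the phenol with a free para position into the para-quinone without touching the isolated olefins, and buffered fluoride then cleaves the silyl ether, which in 20 is a labile vinylogous silyl ester.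

**Compound list**

1 | methyl 3,5-dihydroxy-4-methoxybenzoate | COC(=O)c1cc(O)c(OC)c(O)c1 | starting material
2 | 5-(hydroxymethyl)-2-methoxybenzene-1,3-diol | OCc1cc(O)c(OC)c(O)c1 | intermediate
3 | 2-methoxy-5-methylbenzene-1,3-diol | Cc1cc(O)c(OC)c(O)c1 | intermediate
4 | acrylic acid | C=CC(=O)O | starting material
5 | 7-hydroxy-8-methoxy-5-methylchroman-2-one | O=C1CCc2c(C)cc(O)c(OC)c2O1 | intermediate
6 | 8-methoxy-5-methyl-7-[(triisopropylsilyl)oxy]chroman-2-one | O=C1CCc2c(C)cc(O[Si](C(C)C)(C(C)C)C(C)C)c(OC)c2O1 | intermediate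
7 | 8-methoxy-5-methyl-7-[(triisopropylsilyl)oxy]-4H-chromen-2-yl diphenyl phosphate | O=P(Oc1ccccc1)(Oc1ccccc1)OC1=CCc2c(C)cc(O[Si](C(C)C)(C(C)C)C(C)C)c(OC)c2O1 | intermediate
8 | (2E,6E,10E)-geranylgeraniol, (2E,6E,10E)-3,7,11,15-tetramethylhexadeca-2,6,10,14-tetraen-1-ol | OC/C=C(\C)CC/C=C(\C)CC/C=C(\C)CCC=C(C)C | starting material
9 | (2E,6E,10E)-geranylgeranyl bromide | BrC/C=C(\C)CC/C=C(\C)CC/C=C(\C)CCC=C(C)C | intermediate
10 | 1-(trimethylsilyl)propyne | CC#C[Si](C)(C)C | starting material
11 | trimethyl[(5E,9E,13E)-6,10,14,18-tetramethylnonadeca-5,9,13,17-tetraen-1-yn-1-yl]silane (formed in the flask) | C[Si](C)(C)C#CCC/C=C(\C)CC/C=C(\C)CC/C=C(\C)CCC=C(C)C | intermediate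
12 | (5E,9E,13E)-6,10,14,18-tetramethylnonadeca-5,9,13,17-tetraen-1-yne | C#CCC/C=C(\C)CC/C=C(\C)CC/C=C(\C)CCC=C(C)C | intermediate
13 | dimethyl[(1E,5E,9E,13E)-2,6,10,14,18-pentamethylnonadeca-1,5,9,13,17-pentaen-1-yl]alane (formed in the flask) | C[Al](C)/C=C(\C)CC/C=C(\C)CC/C=C(\C)CC/C=C(\C)CCC=C(C)C | intermediate
14 | (3E,7E,11E,15E)-4,8,12,16,20-pentamethylhenicosa-3,7,11,15,19-pentaen-1-ol | OCC/C=C(\C)CC/C=C(\C)CC/C=C(\C)CC/C=C(\C)CCC=C(C)C | intermediate
15 | (3E,7E,11E,15E)-1-iodo-4,8,12,16,20-pentamethylhenicosa-3,7,11,15,19-pentaene | ICC/C=C(\C)CC/C=C(\C)CC/C=C(\C)CC/C=C(\C)CCC=C(C)C | intermediate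
16 | [(3E,7E,11E,15E)-4,8,12,16,20-pentamethylhenicosa-3,7,11,15,19-pentaen-1-yl]lithium (formed in the flask) | [Li]CC/C=C(\C)CC/C=C(\C)CC/C=C(\C)CC/C=C(\C)CCC=C(C)C | intermediate
17 | chloro[(3E,7E,11E,15E)-4,8,12,16,20-pentamethylhenicosa-3,7,11,15,19-pentaen-1-yl]zinc (formed in the flask) | Cl[Zn]CC/C=C(\C)CC/C=C(\C)CC/C=C(\C)CC/C=C(\C)CCC=C(C)C | intermediate
18 | triisopropyl({8-methoxy-5-methyl-2-[(3E,7E,11E,15E)-4,8,12,16,20-pentamethylhenicosa-3,7,11,15,19-pentaen-1-yl]-4H-chromen-7-yl}oxy)silane | C1(CC/C=C(\C)CC/C=C(\C)CC/C=C(\C)CC/C=C(\C)CCC=C(C)C)=CCc2c(C)cc(O[Si](C(C)C)(C(C)C)C(C)C)c(OC)c2O1 | intermediate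
19 | 2-[(2E,6E,10E,14E,18E)-3,7,11,15,19,23-hexamethyltetracosa-2,6,10,14,18,22-hexaen-1-yl]-6-methoxy-3-methyl-5-[(triisopropylsilyl)oxy]phenol | COc1c(O)c(C/C=C(\C)CC/C=C(\C)CC/C=C(\C)CC/C=C(\C)CC/C=C(\C)CCC=C(C)C)c(C)cc1O[Si](C(C)C)(C(C)C)C(C)C | intermediate
20 | 2-[(2E,6E,10E,14E,18E)-3,7,11,15,19,23-hexamethyltetracosa-2,6,10,14,18,22-hexaen-1-yl]-6-methoxy-3-methyl-5-[(triisopropylsilyl)oxy]-1,4-benzoquinone (formed in the flask) | COC1=C(O[Si](C(C)C)(C(C)C)C(C)C)C(=O)C(C)=C(C/C=C(\C)CC/C=C(\C)CC/C=C(\C)CC/C=C(\C)CC/C=C(\C)CCC=C(C)C)C1=O | intermediate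
21 | 3-demethylubiquinone-6, 3-hydroxy-2-methoxy-5-methyl-6-[(2E,6E,10E,14E,18E)-3,7,11,15,19,23-hexamethyltetracosa-2,6,10,14,18,22-hexaen-1-yl]-1,4-benzoquinone | COC1=C(O)C(=O)C(C)=C(C/C=C(\C)CC/C=C(\C)CC/C=C(\C)CC/C=C(\C)CC/C=C(\C)CCC=C(C)C)C1=O | target

**Total step count:** 12.

**Longest linear sequence:** 8 steps (1 → 2 → 3 → 5 → 6 → 7 → 18 → 19 → 21, steps 1–5 and 10–12). The chain branch (steps 6–9) joins at step 10.

**Steps most likely to fail**

Step 10. Oxidative addition into the electron-rich ketene acetal phosphate may be slow, so that hydrolysis of the phosphate or β-hydride loss from the alkylpalladium overtakes the coupling. The fallback replaces cross-coupling by acyl addition and sets out from lactone 6 and iodide 15. Alkyllithium 16 (t-BuLi, Et2O, −78 °C) is added to 6 at −78 °C so that the aryloxide is expelled and the ring opens to the hydroxy ketone (6E,10E,14E,18E)-1-{2-hydroxy-3-methoxy-6-methyl-4-[(triisopropylsilyl)oxy]phenyl}-7,11,15,19,23-pentamethyltetracosa-6,10,14,18,22-pentaen-3-one F1. Cyclodehydration of its lactol form (pyridinium p-toluenesulfonate, toluene, Dean–Stark) should give the endocyclic enol ether, and the fallback comes back to the route at 18.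

Step 11. The olefin geometry may erode through isomerisation of the alkenylnickel intermediate, or nickel may insert into the aryl C–O bond instead of the vinyl one. The fallback is a copper-mediated 1,2-metallate rearrangement and sets out from phosphate 7 and iodide 15. Stannylation of 7 (Me3SnSnMe3, Pd(PPh3)4, LiCl, THF, 60 °C) gives trimethyl{8-methoxy-5-methyl-7-[(triisopropylsilyl)oxy]-4H-chromen-2-yl}stannane F2, and MeLi (THF, −78 °C) gives {8-methoxy-5-methyl-7-[(triisopropylsilyl)oxy]-4H-chromen-2-yl}lithium F3. F3 and alkyllithium 16 are combined with CuI at −78 °C to give the lithium alkyl(chromenyl)cuprate F4. On warming, the alkyl group should migrate from copper to C2 with inversion and expel the aryloxide, giving the ring-opened alkenylcopper lithium phenoxide F5 with copper cis to C1'. MeI then methylates the C–Cu bond with retention, and after aqueous work-up the fallback comes back to the route at 19.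

Step 12. Attack of the oxidant at the para carbon may be slowed by the flanking methyl and bulky silyloxy groups, so that oxidation at the ortho carbon with loss of the methoxy group competes. The fallback reverses the order of events and sets out from 19. Bu4NF/AcOH (THF, 0 °C, degassed) gives 4-[(2E,6E,10E,14E,18E)-3,7,11,15,19,23-hexamethyltetracosa-2,6,10,14,18,22-hexaen-1-yl]-2-methoxy-5-methylbenzene-1,3-diol F6. Aerobic oxidation (O2, catalytic Co(salen), C16H14CoN2O2, DMF, rt) at its only free ring position should then give the hydroxyquinone directly, and the fallback comes back to the route at 21.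

**Further compounds**

F1 | step 10 | (6E,10E,14E,18E)-1-{2-hydroxy-3-methoxy-6-methyl-4-[(triisopropylsilyl)oxy]phenyl}-7,11,15,19,23-pentamethyltetracosa-6,10,14,18,22-pentaen-3-one | O=C(CCc1c(C)cc(O[Si](C(C)C)(C(C)C)C(C)C)c(OC)c1O)CC/C=C(\C)CC/C=C(\C)CC/C=C(\C)CC/C=C(\C)CCC=C(C)C
F2 | step 11 | trimethyl{8-methoxy-5-methyl-7-[(triisopropylsilyl)oxy]-4H-chromen-2-yl}stannane | C[Sn](C)(C)C1=CCc2c(C)cc(O[Si](C(C)C)(C(C)C)C(C)C)c(OC)c2O1
F3 | step 11 | {8-methoxy-5-methyl-7-[(triisopropylsilyl)oxy]-4H-chromen-2-yl}lithium | [Li]C1=CCc2c(C)cc(O[Si](C(C)C)(C(C)C)C(C)C)c(OC)c2O1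
F4 | step 11 | lithium {8-methoxy-5-methyl-7-[(triisopropylsilyl)oxy]-4H-chromen-2-yl}[(3E,7E,11E,15E)-4,8,12,16,20-pentamethylhenicosa-3,7,11,15,19-pentaen-1-yl]cuprate | [Li+].[Cu-](CC/C=C(\C)CC/C=C(\C)CC/C=C(\C)CC/C=C(\C)CCC=C(C)C)C1=CCc2c(C)cc(O[Si](C(C)C)(C(C)C)C(C)C)c(OC)c2O1
F5 | step 11 | alkenylcopper lithium phenoxide, copper on C3' cis to C1' of the ring-opened (2Z,6E,10E,14E,18E)-7,11,15,19,23-pentamethyltetracosa-2,6,10,14,18,22-hexaenyl chain | [Li]Oc1c(OC)c(O[Si](C(C)C)(C(C)C)C(C)C)cc(C)c1C/C=C(\[Cu])CC/C=C(\C)CC/C=C(\C)CC/C=C(\C)CC/C=C(\C)CCC=C(C)C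
F6 | step 12 | 4-[(2E,6E,10E,14E,18E)-3,7,11,15,19,23-hexamethyltetracosa-2,6,10,14,18,22-hexaen-1-yl]-2-methoxy-5-methylbenzene-1,3-diol | COc1c(O)c(C/C=C(\C)CC/C=C(\C)CC/C=C(\C)CC/C=C(\C)CC/C=C(\C)CCC=C(C)C)c(C)cc1O
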